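Rings are lettered A (3,5-dihydroxyphenoxy end) to E (2,4,6-trihydroxyphenyl end). The route rests on cutting the ring C–O–ring D ether and building ring D from a squarate. Ring D is a hydroquinone: its C1 oxygen (to ring C) is para to the C4 hydroxyl and flanked by the C2 hydroxyl and the C6 ether to ring E. Thermal ring expansion of a 4-hydroxy-4-(1-methoxyvinyl)-3-(2,4,6-trimethoxyphenoxy)cyclobutenone forms one C–C bond and delivers this tetraoxygenated ring with every oxygen in place and ring E already attached. Methylation, one copper-catalysed coupling with a ring A–C bromide and global demethylation finish the synthesis.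

Key step: step 6

Remarks on the chemistry:
- The target has no stereocentre. Compounds 5 and 12 are racemic and their single stereocentres disappear in steps 2 and 6.
- The C4 hydroxyl of ring D is capped as a methyl ether, not a benzyl ether. The final BBr3 step then sets free only bromomethane and no benzylic electrophile that could alkylate the phloroglucinol rings.
- 2-Fluoro-4,6-dimethoxybenzaldehyde, 4-bromo-2,6-dimethoxyphenol and 3,5-dimethoxyphenylboronic acid are taken as purchasable.

Step 1
Reactants: 1 2,4,6-trimethoxybenzaldehyde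
Product: 3 2,4,6-trimethoxyphenol, via 2,4,6-trimethoxyphenyl formate 2 (not isolated)
Conditions: H2O2 (30% aq), H2SO4 (cat.), MeOH, 0 °C → rt, argon
Reagents that add atoms: hydrogen peroxide, OO
Why: Acid-catalysed Dakin oxidation, in which the electron-rich aryl group migrates from carbon to oxygen in the hydroperoxide adduct of the aldehyde and methanol cleaves the resulting formate 2 in the same flask.

Step 2
Reactants: 4 diisopropyl squarate
Product: 6 3-isopropoxycyclobut-3-ene-1,2-dione, via 4-hydroxy-2,3-diisopropoxycyclobut-2-en-1-one 5 (not isolated)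
Conditions: LiAlH(OtBu)3, THF, −78 → 0 °C; aq HCl; then conc. HCl (cat.), CH2Cl2, rt
Reagents that add atoms: none
Why: Hydride 1,2-reduction of one squarate carbonyl followed by acid-promoted collapse of the vinylogous hemiacetal with loss of isopropanol, the standard entry to alkyl semisquarates; the stereocentre of 5 is racemic and is removed when 6 forms.

Step 3
Reactants: 6 3-isopropoxycyclobut-3-ene-1,2-dione
Product: 7 semisquaric acid (3-hydroxycyclobut-3-ene-1,2-dione)
Conditions: 2 M HCl, THF–H2O, rt; evaporate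
Reagents that add atoms: water, O
Why: Acid-catalysed hydrolysis of a vinylogous ester by addition–elimination of water at C3 should give the strongly acidic semisquaric acid, isolated by evaporation.

Step 4
Reactants: 7 semisquaric acid; 3 2,4,6-trimethoxyphenol
Product: 9 3-(2,4,6-trimethoxyphenoxy)cyclobut-3-ene-1,2-dione, via 3-chlorocyclobut-3-ene-1,2-dione 8 (not isolated)
Conditions: (COCl)2, DMF (cat.), CH2Cl2, 0 °C → rt; concentrate; then 3, Et3N, CH2Cl2, −78 → 0 °C
Reagents that add atoms: none
Why: Vilsmeier-type activation turns the vinylogous acid into its vinylogous acid chloride 8, and the phenoxide of 3 then replaces chloride by addition–elimination at C3, the counterpart of an acyl chloride esterification.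

Step 5
Reactants: 9 3-(2,4,6-trimethoxyphenoxy)cyclobut-3-ene-1,2-dione; 10 methyl vinyl ether
Product: 12 racemic 4-hydroxy-4-(1-methoxyvinyl)-3-(2,4,6-trimethoxyphenoxy)cyclobut-2-en-1-one, via 1-methoxyvinyllithium 11 (not isolated)
Conditions: 10, t-BuLi, THF, −78 → 0 °C; then 9, THF, −78 °C; NH4Cl (aq), −78 °C
Reagents that add atoms: none
Why: 1,2-Addition of the hard alkenyllithium at −78 °C should occur at the ketone carbonyl beside the aryloxy carbon, because the other carbonyl is deactivated as a vinylogous ester, which is the regiochemistry established for organolithium additions to alkyl semisquarates; the quaternary carbinol centre forms as a racemate and is destroyed in step 6.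

Step 6
Reactants: 12 racemic 4-hydroxy-4-(1-methoxyvinyl)-3-(2,4,6-trimethoxyphenoxy)cyclobut-2-en-1-one
Product: 15 2-methoxy-6-(2,4,6-trimethoxyphenoxy)benzene-1,4-diol, via dienylketene 13 (not isolated), via cyclohexa-2,4-dienone 14 (not isolated)
Conditions: toluene (degassed), 110 °C, argon
Reagents that add atoms: none
Why: Moore rearrangement: conrotatory 4π electrocyclic opening of the C1–C4 bond of the cyclobutenone gives the dienylketene 13, a 6π electrocyclisation joins the ketene carbon to the terminal CH2 of the methoxyvinyl group (the one new C–C bond), and tautomerisation of the cyclohexa-2,4-dienone 14 aromatises ring D. The closest known reaction type is the thermolysis of squarate-derived 4-alkenyl- and 4-aryl-4-hydroxycyclobutenones to hydroquinones. Ring D is closed as a six-membered carbocycle by a thermally allowed disrotatory 6π electrocyclisation, driven onward by aromatisation. No stereocentre is created and the carbinol centre of 12 is lost. The step needs torquoselectivity, which the donor hydroxyl on the carbinol carbon secures by rotating outward, so that the methoxyvinyl group turns inward toward the ketene. The regiochemistry was fixed by the constitution of 12: the carbinol carbon becomes C1–OH, the ketene carbon C4–OH, the methoxyvinyl carbon C2–OMe and the aryloxy carbon C6–O–ring E.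

Step 7
Reactants: 15 2-methoxy-6-(2,4,6-trimethoxyphenoxy)benzene-1,4-diol
Product: 16 2,4-dimethoxy-6-(2,4,6-trimethoxyphenoxy)phenol
Conditions: MeI (1.05 equiv), K2CO3, acetone, rt, argon
Reagents that add atoms: iodomethane, CI
Why: Williamson O-methylation under weak-base control should cap the C4 hydroxyl, which is the more acidic (two meta oxygen substituents) and unhindered, while the C1 hydroxyl is flanked by methoxy and aryloxy groups and hydrogen-bonded.

Step 8
Reactants: 17 4-bromo-2,6-dimethoxyphenol; 18 2-fluoro-4,6-dimethoxybenzaldehyde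
Product: 19 2-(4-bromo-2,6-dimethoxyphenoxy)-4,6-dimethoxybenzaldehyde
Conditions: Cs2CO3, DMSO, 110 °C
Reagents that add atoms: none
Why: Nucleophilic aromatic substitution (SNAr), in which the phenoxide displaces the fluoride ortho to the formyl group through a Meisenheimer intermediate while the unactivated aryl bromide stays untouched.

Step 9
Reactants: 19 2-(4-bromo-2,6-dimethoxyphenoxy)-4,6-dimethoxybenzaldehyde
Product: 21 2-(4-bromo-2,6-dimethoxyphenoxy)-4,6-dimethoxyphenol, via aryl formate 20 (not isolated)
Conditions: H2O2 (30% aq), H2SO4 (cat.), MeOH, rt, argon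
Reagents that add atoms: hydrogen peroxide, OO
Why: Acid-catalysed Dakin oxidation as in step 1, favoured by the ortho and para oxygen substituents that raise the migratory aptitude of the aryl group; the aryl bromide and the diaryl ether are inert to H2O2.

Step 10
Reactants: 21 2-(4-bromo-2,6-dimethoxyphenoxy)-4,6-dimethoxyphenol; 22 3,5-dimethoxyphenylboronic acid
Product: 23 5-bromo-2-[2-(3,5-dimethoxyphenoxy)-3,5-dimethoxyphenoxy]-1,3-dimethoxybenzene (ring A–C bromide)
Conditions: Cu(OAc)2, pyridine, 4 Å MS, CH2Cl2, O2 (balloon), rt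
Reagents that add atoms: none
Why: Chan–Lam–Evans oxidative O-arylation with an unhindered arylboronic acid at room temperature should form the ring A–O–ring B ether at the flanked phenol and leave the aryl bromide intact, which a copper-catalysed aryl halide coupling at this stage would not.

Step 11
Reactants: 16 2,4-dimethoxy-6-(2,4,6-trimethoxyphenoxy)phenol; 23 ring A–C bromide
Product: 24 undeca-O-methyl ether of the target, 1-[4-[2-(3,5-dimethoxyphenoxy)-3,5-dimethoxyphenoxy]-3,5-dimethoxyphenoxy]-2,4-dimethoxy-6-(2,4,6-trimethoxyphenoxy)benzene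
Conditions: CuI, picolinic acid, K3PO4, DMSO, 100 °C, argon
Reagents that add atoms: none
Why: Ullmann-type diaryl ether synthesis under ligand-accelerated CuI catalysis, in which the picolinate-ligated monovalent copper phenoxide of the hindered phenol 16 should react with the C–Br bond of 23, which has two ortho hydrogens and is the only carbon–halogen bond in either partner.

Step 12
Reactants: 24 undeca-O-methyl ether of the target
Product: 25 CNP0018313.0, 4-{4-[2-(3,5-dihydroxyphenoxy)-3,5-dihydroxyphenoxy]-3,5-dihydroxyphenoxy}-5-(2,4,6-trihydroxyphenoxy)benzene-1,3-diol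
Conditions: BBr3 (excess), CH2Cl2, −78 °C → rt; then MeOH, H2O
Reagents that add atoms: none
Why: Lewis acid-mediated cleavage of all eleven aryl methyl ethers by BBr3 (bromide attacks the methyl group of the boron-complexed ether) should leave the diaryl ether bonds intact, as is usual for permethylated phlorotannins.

Compound list
1 | 2,4,6-trimethoxybenzaldehyde | COc1cc(OC)c(C=O)c(OC)c1 | starting material
2 | 2,4,6-trimethoxyphenyl formate | COc1cc(OC)c(OC=O)c(OC)c1 | intermediate
3 | 2,4,6-trimethoxyphenol | COc1cc(OC)c(O)c(OC)c1 | intermediate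
4 | diisopropyl squarate | CC(C)OC1=C(OC(C)C)C(=O)C1=O | starting material
5 | 4-hydroxy-2,3-diisopropoxycyclobut-2-en-1-one (racemic) | CC(C)OC1=C(OC(C)C)C(O)C1=O | intermediate
6 | 3-isopropoxycyclobut-3-ene-1,2-dione | CC(C)OC1=CC(=O)C1=O | intermediate
7 | semisquaric acid (3-hydroxycyclobut-3-ene-1,2-dione) | OC1=CC(=O)C1=O | intermediate
8 | 3-chlorocyclobut-3-ene-1,2-dione | ClC1=CC(=O)C1=O | intermediate
9 | 3-(2,4,6-trimethoxyphenoxy)cyclobut-3-ene-1,2-dione | COc1cc(OC)c(OC2=CC(=O)C2=O)c(OC)c1 | intermediate
10 | methyl vinyl ether | COC=C | starting material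
11 | 1-methoxyvinyllithium | [Li]C(=C)OC | intermediate
12 | 4-hydroxy-4-(1-methoxyvinyl)-3-(2,4,6-trimethoxyphenoxy)cyclobut-2-en-1-one (racemic) | O=C1C=C(Oc2c(OC)cc(OC)cc2OC)C1(O)C(OC)=C | intermediate
13 | (3Z)-4-hydroxy-5-methoxy-3-(2,4,6-trimethoxyphenoxy)hexa-1,3,5-trien-1-one (dienylketene) | O=C=C/C(Oc1c(OC)cc(OC)cc1OC)=C(O)\C(OC)=C | intermediate
14 | 4-hydroxy-5-methoxy-3-(2,4,6-trimethoxyphenoxy)cyclohexa-2,4-dien-1-one | O=C1CC(OC)=C(O)C(Oc2c(OC)cc(OC)cc2OC)=C1 | intermediate
15 | 2-methoxy-6-(2,4,6-trimethoxyphenoxy)benzene-1,4-diol (ring D–E dimer) | Oc1cc(OC)c(O)c(Oc2c(OC)cc(OC)cc2OC)c1 | intermediate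
16 | 2,4-dimethoxy-6-(2,4,6-trimethoxyphenoxy)phenol | COc1cc(OC)c(O)c(Oc2c(OC)cc(OC)cc2OC)c1 | intermediate
17 | 4-bromo-2,6-dimethoxyphenol | COc1cc(Br)cc(OC)c1O | starting material
18 | 2-fluoro-4,6-dimethoxybenzaldehyde | COc1cc(F)c(C=O)c(OC)c1 | starting material
19 | 2-(4-bromo-2,6-dimethoxyphenoxy)-4,6-dimethoxybenzaldehyde | COc1cc(OC)c(C=O)c(Oc2c(OC)cc(Br)cc2OC)c1 | intermediate
20 | 2-(4-bromo-2,6-dimethoxyphenoxy)-4,6-dimethoxyphenyl formate | COc1cc(OC)c(OC=O)c(Oc2c(OC)cc(Br)cc2OC)c1 | intermediate
21 | 2-(4-bromo-2,6-dimethoxyphenoxy)-4,6-dimethoxyphenol | COc1cc(OC)c(O)c(Oc2c(OC)cc(Br)cc2OC)c1 | intermediate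
22 | 3,5-dimethoxyphenylboronic acid | COc1cc(OC)cc(B(O)O)c1 | starting material
23 | 5-bromo-2-[2-(3,5-dimethoxyphenoxy)-3,5-dimethoxyphenoxy]-1,3-dimethoxybenzene | COc1cc(OC)cc(Oc2c(OC)cc(OC)cc2Oc2c(OC)cc(Br)cc2OC)c1 | intermediate
24 | 1-[4-[2-(3,5-dimethoxyphenoxy)-3,5-dimethoxyphenoxy]-3,5-dimethoxyphenoxy]-2,4-dimethoxy-6-(2,4,6-trimethoxyphenoxy)benzene | COc1cc(OC)cc(Oc2c(OC)cc(OC)cc2Oc2c(OC)cc(Oc3c(OC)cc(OC)cc3Oc3c(OC)cc(OC)cc3OC)cc2OC)c1 | intermediate
25 | CNP0018313.0, 4-{4-[2-(3,5-dihydroxyphenoxy)-3,5-dihydroxyphenoxy]-3,5-dihydroxyphenoxy}-5-(2,4,6-trihydroxyphenoxy)benzene-1,3-diol | Oc1cc(O)cc(Oc2c(O)cc(O)cc2Oc2c(O)cc(Oc3c(O)cc(O)cc3Oc3c(O)cc(O)cc3O)cc2O)c1 | target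

Total step count: 12.
Longest linear sequence: 8 steps (steps 2, 3, 4, 5, 6, 7, 11, 12, from diisopropyl squarate 4).

Steps most likely to fail

1. Step 11. The C–O bond may form too slowly at the doubly flanked phenoxide of 16, so that reduction of the C–Br bond of 23 and oxidative decomposition of the electron-rich phenoxide at 100 °C outrun the coupling. The fallback sets out from 16 and comes back at 24, and it replaces the copper–aryl halide coupling by metal-free SNAr/Dakin cycles that grow rings C and B onto 16. The caesium phenoxide of 16 should displace the fluoride para to the formyl group of purchased 4-fluoro-2,6-dimethoxybenzaldehyde (Cs2CO3, DMSO, 110 °C) to give the ring C–E aldehyde F1. Dakin oxidation (H2O2, cat. H2SO4, MeOH) should pass through the ring C–E formate F2 to the ring C–E phenol F3. A second SNAr with 18 should give the ring B–E aldehyde F4, and a second Dakin oxidation through the ring B–E formate F5 should give the ring B–E phenol F6. This phenol is O-arylated with 22 under the conditions of step 10 to give 24.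

2. Step 10. Transmetalation and C–O bond formation at the flanked phenol may be slow, so that the boronic acid is consumed by protodeboronation and homocoupling and the trioxygenated phenol is oxidised by divalent copper and oxygen. The fallback sets out from 21 and comes back at 23, and it uses metal-free arylation with a diaryliodonium salt. The salt, (3,5-dimethoxyphenyl)(2,4,6-trimethoxyphenyl)iodonium tosylate F7, would be made in one pot from purchased 1-iodo-3,5-dimethoxybenzene (mCPBA, TsOH·H2O, MeCN, then 1,3,5-trimethoxybenzene). With K2CO3 in toluene at 55 °C the phenoxide of 21 should attack trivalent iodine, and ligand coupling should transfer the 3,5-dimethoxyphenyl group, the trimethoxyphenyl group serving as the ligand that is not transferred. The aryl bromide is inert under these conditions.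

3. Step 5. The alkenyllithium may attack the aryloxy-bearing carbon with loss of aryloxide, or the wrong carbonyl, and the enol ether of 12 may hydrolyse on work-up. The fallback sets out from 3 and comes back at 16. It gives up the ring expansion and is held only in reserve. SNAr of the phenoxide of 3 on 18 (Cs2CO3, DMSO, 110 °C) should give 2,4-dimethoxy-6-(2,4,6-trimethoxyphenoxy)benzaldehyde F8, and Dakin oxidation (H2O2, cat. H2SO4, MeOH) through the ring D–E formate F9 should give 16 directly.

Further compounds
F1 | step 11 | 4-[2,4-dimethoxy-6-(2,4,6-trimethoxyphenoxy)phenoxy]-2,6-dimethoxybenzaldehyde | O=Cc1c(OC)cc(Oc2c(OC)cc(OC)cc2Oc2c(OC)cc(OC)cc2OC)cc1OC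
F2 | step 11 | 4-[2,4-dimethoxy-6-(2,4,6-trimethoxyphenoxy)phenoxy]-2,6-dimethoxyphenyl formate | O=COc1c(OC)cc(Oc2c(OC)cc(OC)cc2Oc2c(OC)cc(OC)cc2OC)cc1OC
F3 | step 11 | 4-[2,4-dimethoxy-6-(2,4,6-trimethoxyphenoxy)phenoxy]-2,6-dimethoxyphenol | Oc1c(OC)cc(Oc2c(OC)cc(OC)cc2Oc2c(OC)cc(OC)cc2OC)cc1OC
F4 | step 11 | 2-{4-[2,4-dimethoxy-6-(2,4,6-trimethoxyphenoxy)phenoxy]-2,6-dimethoxyphenoxy}-4,6-dimethoxybenzaldehyde | COc1cc(OC)c(C=O)c(Oc2c(OC)cc(Oc3c(OC)cc(OC)cc3Oc3c(OC)cc(OC)cc3OC)cc2OC)c1
F5 | step 11 | 2-{4-[2,4-dimethoxy-6-(2,4,6-trimethoxyphenoxy)phenoxy]-2,6-dimethoxyphenoxy}-4,6-dimethoxyphenyl formate | COc1cc(OC)c(OC=O)c(Oc2c(OC)cc(Oc3c(OC)cc(OC)cc3Oc3c(OC)cc(OC)cc3OC)cc2OC)c1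
F6 | step 11 | 2-{4-[2,4-dimethoxy-6-(2,4,6-trimethoxyphenoxy)phenoxy]-2,6-dimethoxyphenoxy}-4,6-dimethoxyphenol | COc1cc(OC)c(O)c(Oc2c(OC)cc(Oc3c(OC)cc(OC)cc3Oc3c(OC)cc(OC)cc3OC)cc2OC)c1
F7 | step 10 | (3,5-dimethoxyphenyl)(2,4,6-trimethoxyphenyl)iodonium 4-methylbenzenesulfonate | COc1cc(OC)cc([I+]c2c(OC)cc(OC)cc2OC)c1.Cc1ccc(cc1)S(=O)(=O)[O-]
F8 | step 5 | 2,4-dimethoxy-6-(2,4,6-trimethoxyphenoxy)benzaldehyde | COc1cc(OC)c(C=O)c(Oc2c(OC)cc(OC)cc2OC)c1
F9 | step 5 | 2,4-dimethoxy-6-(2,4,6-trimethoxyphenoxy)phenyl formate | COc1cc(OC)c(OC=O)c(Oc2c(OC)cc(OC)cc2OC)c1
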